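**Retrosynthetic overview**
- The strategy rests on C4 of ring C. It is a lone carbonyl carbon between C4a of ring A and the C3=C2 unit that carries ring B, so it is treated as one molecule of CO. Ring C is cut at C4a–C4, C4–C3 and O1–C2 into a ring-A o-iodophenol, CO and a ring-B arylacetylene.
- Rings A and B are bought as benzenes. Ring C is the only ring formed, in one operation. The 3-OH is added afterwards at C3 by lithiation, borylation and oxidation, then the silyl and benzyl groups are removed.
- The iodophenol comes from 3-hydroxy-4,5-dimethoxybenzaldehyde by silylation, Baeyer–Villiger oxidation with methanolysis, and iodination ortho to OH on the side away from the bulky silyl ether.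
- The arylacetylene comes from O-benzyl-5-bromosalicylaldehyde. It undergoes a Wittig reaction with the phosphonium salt of (R)-3-bromo-2-methylpropan-1-ol, which supplies the only stereocentre, followed by diimide reduction and Sonogashira ethynylation.

Key step: step 11

Remark on the chemistry: the Wittig alkene is drawn as the Z isomer expected from a non-stabilised ylide. Any E isomer would be reduced to the same saturated chain in the following step.

**Route**

Step 1
Reactants: 1 3-hydroxy-4,5-dimethoxybenzaldehyde
Product: 2 3,4-dimethoxy-5-[(triisopropylsilyl)oxy]benzaldehyde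
Conditions: TIPSCl, imidazole, DMF, rt
Reagents that add atoms: triisopropylsilyl chloride, CC(C)[Si](Cl)(C(C)C)C(C)C
Why: Standard imidazole-promoted O-silylation of the only free phenol installs the bulky group that later becomes the 7-O protecting group and steers the iodination.

Step 2
Reactants: 2 3,4-dimethoxy-5-[(triisopropylsilyl)oxy]benzaldehyde
Product: 4 3,4-dimethoxy-5-[(triisopropylsilyl)oxy]phenol, via aryl formate 3 (not isolated)
Conditions: mCPBA, CH2Cl2, 0 °C to rt; wash with aq Na2S2O3/NaHCO3; then Et3N (cat.), MeOH, rt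
Reagents that add atoms: m-chloroperbenzoic acid, O=C(OO)c1cccc(Cl)c1
Why: In this Baeyer–Villiger (Dakin-type) oxidation the electron-rich trioxygenated aryl group migrates in preference to hydride, and the labile aryl formate is methanolysed under amine catalysis too mild to touch the aryl TIPS ether.

Step 3
Reactants: 4 3,4-dimethoxy-5-[(triisopropylsilyl)oxy]phenol
Product: 5 2-iodo-3,4-dimethoxy-5-[(triisopropylsilyl)oxy]phenol
Conditions: NIS (1.0 equiv), dry MeCN, −20 to 0 °C, dark
Reagents that add atoms: N-iodosuccinimide, O=C1CCC(=O)N1I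
Why: In this electrophilic aromatic iodination the position para to OH is blocked by OMe, and of the two ortho sites the one next to OSi(iPr)3 is screened by the isopropyl groups, so the large iodonium electrophile should enter between OH and OMe.

Step 4
Reactants: 6 (R)-3-bromo-2-methylpropan-1-ol
Product: 7 (R)-[(3-bromo-2-methylpropoxy)methyl]benzene
Conditions: BnOC(=NH)CCl3, TfOH (cat.), CH2Cl2/cyclohexane, 0 °C to rt
Reagents that add atoms: benzyl 2,2,2-trichloroacetimidate, N=C(OCc1ccccc1)C(Cl)(Cl)Cl
Why: Acid-catalysed imidate benzylation protects the primary alcohol without base, so oxetane formation and HBr loss are avoided and the purchased stereocentre is not involved.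

Step 5
Reactants: 7 (R)-[(3-bromo-2-methylpropoxy)methyl]benzene
Product: 8 [(R)-3-(benzyloxy)-2-methylpropyl]triphenylphosphonium bromide
Conditions: PPh3, MeCN, 100 °C (sealed tube), 48 h
Reagents that add atoms: triphenylphosphine, c1ccc(cc1)P(c1ccccc1)c1ccccc1
Why: This is an SN2 quaternisation of triphenylphosphine by a primary, β-branched bromide, which is slow but clean on prolonged heating and leaves the adjacent stereocentre untouched.

Step 6
Reactants: 9 5-bromosalicylaldehyde
Product: 10 2-(benzyloxy)-5-bromobenzaldehyde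
Conditions: BnBr, K2CO3, DMF, rt to 50 °C
Reagents that add atoms: benzyl bromide, BrCc1ccccc1
Why: Williamson etherification of the acidic salicylaldehyde phenol is routine and masks the future 4'-OH as a group that is removed in the last step.

Step 7
Reactants: 8 [(R)-3-(benzyloxy)-2-methylpropyl]triphenylphosphonium bromide; 10 2-(benzyloxy)-5-bromobenzaldehyde
Product: 12 1-(benzyloxy)-2-[(1Z,3S)-4-(benzyloxy)-3-methylbut-1-en-1-yl]-4-bromobenzene, via phosphorus ylide 11 (not isolated)
Conditions: 8, NaHMDS, THF, 0 °C; then 10, −78 °C to rt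
Reagents that add atoms: none
Why: Wittig olefination with a non-stabilised ylide joins the side chain to ring B, and the stereocentre β to phosphorus carries no acidic hydrogen, so it is carried over unchanged.

Step 8
Reactants: 12 1-(benzyloxy)-2-[(1Z,3S)-4-(benzyloxy)-3-methylbut-1-en-1-yl]-4-bromobenzene
Product: 13 1-(benzyloxy)-2-[(3S)-4-(benzyloxy)-3-methylbutyl]-4-bromobenzene
Conditions: TsNHNH2 (excess, in portions), NaOAc buffer, DME/H2O, reflux
Reagents that add atoms: none
Why: Diimide reduction transfers H2 in a concerted way to the C=C bond only, so the C–Br bond and both benzyl ethers survive and no metal hydride is present to isomerise the alkene through the allylic stereocentre.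

Step 9
Reactants: 13 1-(benzyloxy)-2-[(3S)-4-(benzyloxy)-3-methylbutyl]-4-bromobenzene
Product: 14 ({4-(benzyloxy)-3-[(3S)-4-(benzyloxy)-3-methylbutyl]phenyl}ethynyl)trimethylsilane
Conditions: TMS-acetylene, PdCl2(PPh3)2 (cat.), CuI (cat.), Et3N/DMF, 80 °C, sealed tube
Reagents that add atoms: ethynyltrimethylsilane, C#C[Si](C)(C)C
Why: Sonogashira coupling at the only C–halogen bond is established for alkoxy-substituted aryl bromides on heating, and the silyl cap prevents double coupling.

Step 10
Reactants: 14 ({4-(benzyloxy)-3-[(3S)-4-(benzyloxy)-3-methylbutyl]phenyl}ethynyl)trimethylsilane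
Product: 15 1-(benzyloxy)-2-[(3S)-4-(benzyloxy)-3-methylbutyl]-4-ethynylbenzene
Conditions: K2CO3 (cat.), MeOH/THF, rt
Reagents that add atoms: none
Why: Methoxide-catalysed protodesilylation of an alkynylsilane is fast and selective, and nothing else in the molecule is base-sensitive.

Step 11
Reactants: 5 2-iodo-3,4-dimethoxy-5-[(triisopropylsilyl)oxy]phenol; 15 1-(benzyloxy)-2-[(3S)-4-(benzyloxy)-3-methylbutyl]-4-ethynylbenzene; 16 carbon monoxide
Product: 19 protected flavone (2-{4-(benzyloxy)-3-[(3S)-4-(benzyloxy)-3-methylbutyl]phenyl}-5,6-dimethoxy-7-[(triisopropylsilyl)oxy]-4H-chromen-4-one), via hydroxyaryl ynone 17 (not isolated), via diethylamino enone 18 (not isolated)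
Conditions: PdCl2(dppf) (5 mol %), CO (5 bar), dry degassed Et2NH, 80 °C, autoclave, no copper
Reagents that add atoms: carbon monoxide 16, [C-]#[O+]; diethylamine, CCNCC (held only in 18)
Why: Pd(0) inserts into the C–I bond of 5, CO migrates into the aryl–Pd bond to give the aroyl-palladium (C4a–C4), and amine-assisted alkynylation with 15 followed by reductive elimination gives the o-hydroxyaryl ynone 17 (C4–C3). Diethylamine then adds to the β-carbon of the ynone to give enaminone 18, and the C8a phenol oxygen attacks that same carbon (C2) and expels the amine, an addition–elimination that amounts to a 6-endo closure of ring C (O1–C2). The closest known reaction type is the palladium-catalysed carbonylative annulation of o-iodophenols with terminal arylacetylenes in a secondary amine, an established flavone synthesis. No stereocentre is formed, and the side-chain methyl centre is remote, neither allylic nor acidic, and is not touched. Three selectivities are needed: CO insertion ahead of direct alkynylation (which would lead on to a 2-arylbenzofuran) is helped by the electron-rich, doubly ortho-substituted aryl-palladium, by CO pressure and by leaving out copper; 6-endo rather than 5-exo (aurone) closure is enforced by the enaminone, whose only electrophilic carbon is C2; and the 5,6-dimethoxy-7-silyloxy pattern is fixed by the iodine sitting between OH and OMe in 5.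

Step 12
Reactants: 19 protected flavone
Product: 22 protected flavonol (2-{4-(benzyloxy)-3-[(3S)-4-(benzyloxy)-3-methylbutyl]phenyl}-3-hydroxy-5,6-dimethoxy-7-[(triisopropylsilyl)oxy]-4H-chromen-4-one), via 3-lithioflavone 20 (not isolated), via lithium trimethoxyborate 21 (not isolated)
Conditions: LDA (1.5 equiv), THF, −78 °C; B(OMe)3, −78 to 0 °C; AcOH, 30% H2O2, 0 °C to rt
Reagents that add atoms: hydrogen peroxide, OO; trimethyl borate, COB(OC)OC (held only in 21); lithium diisopropylamide, [Li]N(C(C)C)C(C)C (lithium held only in 20 and 21)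
Why: The C3–H next to the C4 carbonyl is the most acidic C–H and is removed by LDA with carbonyl-assisted lithiation, a known flavone reaction, and trapping as the borate followed by 1,2-aryl migration to peroxide oxygen under acidic buffering gives the 3-OH without cleaving the silyl ether.

Step 13
Reactants: 22 protected flavonol
Product: 23 2-{4-(benzyloxy)-3-[(3S)-4-(benzyloxy)-3-methylbutyl]phenyl}-3,7-dihydroxy-5,6-dimethoxy-4H-chromen-4-one
Conditions: TBAF, AcOH (1:1), THF, 0 °C
Reagents that add atoms: none
Why: Fluoride-driven cleavage of the aryl silyl ether is especially easy here because the 7-oxide is a vinylogous carboxylate leaving group, and the acetic acid buffer keeps the flavonol from standing as an air-sensitive anion.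

Step 14
Reactants: 23 2-{4-(benzyloxy)-3-[(3S)-4-(benzyloxy)-3-methylbutyl]phenyl}-3,7-dihydroxy-5,6-dimethoxy-4H-chromen-4-one
Product: 24 3,7-dihydroxy-2-{4-hydroxy-3-[(3S)-4-hydroxy-3-methylbutyl]phenyl}-5,6-dimethoxy-4H-chromen-4-one (CNP0253239.1)
Conditions: H2 (1 atm), 10% Pd/C, EtOAc/MeOH, rt
Reagents that add atoms: none
Why: Catalytic hydrogenolysis removes the aryl and the alkyl benzyl ether together, while the fully substituted C2=C3 bond of the flavonol and the methyl ethers are inert at atmospheric pressure and the stereocentre is not adjacent to any reacting bond.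

**Compound list**
1 | 3-hydroxy-4,5-dimethoxybenzaldehyde | COc1cc(C=O)cc(O)c1OC | starting material
2 | 3,4-dimethoxy-5-[(triisopropylsilyl)oxy]benzaldehyde | COc1cc(C=O)cc(O[Si](C(C)C)(C(C)C)C(C)C)c1OC | intermediate
3 | 3,4-dimethoxy-5-[(triisopropylsilyl)oxy]phenyl formate | COc1cc(OC=O)cc(O[Si](C(C)C)(C(C)C)C(C)C)c1OC | intermediate
4 | 3,4-dimethoxy-5-[(triisopropylsilyl)oxy]phenol | COc1cc(O)cc(O[Si](C(C)C)(C(C)C)C(C)C)c1OC | intermediate
5 | 2-iodo-3,4-dimethoxy-5-[(triisopropylsilyl)oxy]phenol | COc1c(O[Si](C(C)C)(C(C)C)C(C)C)cc(O)c(I)c1OC | intermediate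
6 | (R)-3-bromo-2-methylpropan-1-ol | BrC[C@H](C)CO | starting material
7 | (R)-[(3-bromo-2-methylpropoxy)methyl]benzene | BrC[C@H](C)COCc1ccccc1 | intermediate
8 | [(R)-3-(benzyloxy)-2-methylpropyl]triphenylphosphonium bromide | [Br-].c1ccccc1[P+](c1ccccc1)(c1ccccc1)C[C@H](C)COCc1ccccc1 | intermediate
9 | 5-bromosalicylaldehyde | O=Cc1cc(Br)ccc1O | starting material
10 | 2-(benzyloxy)-5-bromobenzaldehyde | O=Cc1cc(Br)ccc1OCc1ccccc1 | intermediate
11 | [(R)-3-(benzyloxy)-2-methylpropylidene]triphenylphosphorane | c1ccccc1P(c1ccccc1)(c1ccccc1)=C[C@H](C)COCc1ccccc1 | intermediate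
12 | 1-(benzyloxy)-2-[(1Z,3S)-4-(benzyloxy)-3-methylbut-1-en-1-yl]-4-bromobenzene | Brc1ccc(OCc2ccccc2)c(/C=C\[C@H](C)COCc2ccccc2)c1 | intermediate
13 | 1-(benzyloxy)-2-[(3S)-4-(benzyloxy)-3-methylbutyl]-4-bromobenzene | Brc1ccc(OCc2ccccc2)c(CC[C@H](C)COCc2ccccc2)c1 | intermediate
14 | ({4-(benzyloxy)-3-[(3S)-4-(benzyloxy)-3-methylbutyl]phenyl}ethynyl)trimethylsilane | C[Si](C)(C)C#Cc1ccc(OCc2ccccc2)c(CC[C@H](C)COCc2ccccc2)c1 | intermediate
15 | 1-(benzyloxy)-2-[(3S)-4-(benzyloxy)-3-methylbutyl]-4-ethynylbenzene | C#Cc1ccc(OCc2ccccc2)c(CC[C@H](C)COCc2ccccc2)c1 | intermediate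
16 | carbon monoxide | [C-]#[O+] | starting material
17 | 3-{4-(benzyloxy)-3-[(3S)-4-(benzyloxy)-3-methylbutyl]phenyl}-1-{2-hydroxy-5,6-dimethoxy-4-[(triisopropylsilyl)oxy]phenyl}prop-2-yn-1-one | COc1c(O[Si](C(C)C)(C(C)C)C(C)C)cc(O)c(C(=O)C#Cc2ccc(OCc3ccccc3)c(CC[C@H](C)COCc3ccccc3)c2)c1OC | intermediate
18 | 3-{4-(benzyloxy)-3-[(3S)-4-(benzyloxy)-3-methylbutyl]phenyl}-3-(diethylamino)-1-{2-hydroxy-5,6-dimethoxy-4-[(triisopropylsilyl)oxy]phenyl}prop-2-en-1-one (alkene geometry not relevant) | COc1c(O[Si](C(C)C)(C(C)C)C(C)C)cc(O)c(C(=O)C=C(N(CC)CC)c2ccc(OCc3ccccc3)c(CC[C@H](C)COCc3ccccc3)c2)c1OC | intermediate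
19 | 2-{4-(benzyloxy)-3-[(3S)-4-(benzyloxy)-3-methylbutyl]phenyl}-5,6-dimethoxy-7-[(triisopropylsilyl)oxy]-4H-chromen-4-one | COc1c(O[Si](C(C)C)(C(C)C)C(C)C)cc2oc(-c3ccc(OCc4ccccc4)c(CC[C@H](C)COCc4ccccc4)c3)cc(=O)c2c1OC | intermediate
20 | 3-lithio derivative of 19 | COc1c(O[Si](C(C)C)(C(C)C)C(C)C)cc2oc(-c3ccc(OCc4ccccc4)c(CC[C@H](C)COCc4ccccc4)c3)c([Li])c(=O)c2c1OC | intermediate
21 | lithium (flavon-3-yl)trimethoxyborate derived from 20 | [Li+].COc1c(O[Si](C(C)C)(C(C)C)C(C)C)cc2oc(-c3ccc(OCc4ccccc4)c(CC[C@H](C)COCc4ccccc4)c3)c([B-](OC)(OC)OC)c(=O)c2c1OC | intermediate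
22 | 2-{4-(benzyloxy)-3-[(3S)-4-(benzyloxy)-3-methylbutyl]phenyl}-3-hydroxy-5,6-dimethoxy-7-[(triisopropylsilyl)oxy]-4H-chromen-4-one | COc1c(O[Si](C(C)C)(C(C)C)C(C)C)cc2oc(-c3ccc(OCc4ccccc4)c(CC[C@H](C)COCc4ccccc4)c3)c(O)c(=O)c2c1OC | intermediate
23 | 2-{4-(benzyloxy)-3-[(3S)-4-(benzyloxy)-3-methylbutyl]phenyl}-3,7-dihydroxy-5,6-dimethoxy-4H-chromen-4-one | COc1c(O)cc2oc(-c3ccc(OCc4ccccc4)c(CC[C@H](C)COCc4ccccc4)c3)c(O)c(=O)c2c1OC | intermediate
24 | 3,7-dihydroxy-2-{4-hydroxy-3-[(3S)-4-hydroxy-3-methylbutyl]phenyl}-5,6-dimethoxy-4H-chromen-4-one | COc1c(O)cc2oc(-c3ccc(O)c(CC[C@H](C)CO)c3)c(O)c(=O)c2c1OC | target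

**Step count**
Total steps: 14.
Longest linear sequence: 10 steps (6 to 24 through steps 4, 5, 7, 8, 9, 10, 11, 12, 13 and 14).

**Steps most likely to fail**

1. Step 11 (key step).
- What may go wrong: oxidative addition into the hindered, electron-rich C–I bond may be slow. The aroyl-palladium may be captured by diethylamine (aminocarbonylation). Alkynylation may precede CO insertion and be followed by benzofuran closure. The silyl ether may be lost in hot amine.
- Fallback: it sets out from 15 and 5 and returns to the route at 17, and through it at 19. The C4 carbon is delivered already bound to the alkyne instead of as gas.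
- Alkyne 15 is deprotonated with n-BuLi (THF, −78 °C) to the lithium acetylide F1. Acylation with N-methoxy-N-methylcarbamoyl chloride gives the alkynyl Weinreb amide F2.
- Iodophenol 5 is treated with n-BuLi (2.1 equiv, THF, −78 °C; O–H deprotonation, then iodine–lithium exchange) to give the lithium 2-lithiophenoxide F3. This adds once to F2 and gives, after NH4Cl quench, ynone 17, now isolated.
- Stirring 17 with Et2NH in EtOH carries it through 18 to 19.

2. Step 3.
- What may go wrong: the iodonium may attack the other free ortho position, between OH and OSi, which lies para to a methoxy group and is electronically slightly favoured. Second iodination and oxidation of the electron-rich phenol to quinone-type material are also possible.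
- Fallback: it sets out from 4 and returns at 5. Directed ortho-metalation replaces electrophilic substitution.
- Phenol 4 is converted (MOMCl, iPr2NEt, CH2Cl2) into the methoxymethyl ether F4.
- n-BuLi (THF, 0 °C) should remove the proton flanked by OMOM and OMe, where two coordinating oxygens cooperate, and not the one beside the bulky, non-coordinating silyloxy group. This gives the aryllithium F5.
- Iodine quench gives the iodinated methoxymethyl ether F6. Catalytic HCl in MeOH, which an aryl TIPS ether tolerates, frees phenol 5.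

3. Step 12.
- What may go wrong: the 3-lithiated pyranone may ring-open by β-elimination of the C8a phenoxide on warming. Competing deprotonation at the O-benzyl CH2 groups may lead to Wittig rearrangement. Trapping by the borate may be incomplete.
- Fallback: it sets out from 19 and returns at 22. Electrophilic oxygen transfer replaces deprotonation.
- Dimethyldioxirane (acetone/CH2Cl2, 0 °C) epoxidises the C2=C3 enol-ether double bond to the 2,3-epoxyflavanone F7. The mixture of epoxide diastereomers is of no consequence.
- Catalytic p-TsOH opens the epoxide at C2, and loss of the C3 proton gives flavonol 22.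

**Further compounds**
F1 | step 11 | lithium acetylide of 15 | [Li]C#Cc1ccc(OCc2ccccc2)c(CC[C@H](C)COCc2ccccc2)c1
F2 | step 11 | 3-{4-(benzyloxy)-3-[(3S)-4-(benzyloxy)-3-methylbutyl]phenyl}-N-methoxy-N-methylprop-2-ynamide | CON(C)C(=O)C#Cc1ccc(OCc2ccccc2)c(CC[C@H](C)COCc2ccccc2)c1
F3 | step 11 | lithium 2-lithio-3,4-dimethoxy-5-[(triisopropylsilyl)oxy]phenoxide | COc1c(O[Si](C(C)C)(C(C)C)C(C)C)cc(O[Li])c([Li])c1OC
F4 | step 3 | [2,3-dimethoxy-5-(methoxymethoxy)phenoxy]triisopropylsilane | COCOc1cc(O[Si](C(C)C)(C(C)C)C(C)C)c(OC)c(OC)c1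
F5 | step 3 | aryllithium of F4, lithiated between OMOM and OMe | COCOc1cc(O[Si](C(C)C)(C(C)C)C(C)C)c(OC)c(OC)c1[Li]
F6 | step 3 | [4-iodo-2,3-dimethoxy-5-(methoxymethoxy)phenoxy]triisopropylsilane | COCOc1cc(O[Si](C(C)C)(C(C)C)C(C)C)c(OC)c(OC)c1I
F7 | step 12 | 2,3-epoxide of 19 (epoxide diastereomers) | COc1c(O[Si](C(C)C)(C(C)C)C(C)C)cc2OC3(c4ccc(OCc5ccccc5)c(CC[C@H](C)COCc5ccccc5)c4)OC3C(=O)c2c1OC
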